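**Remark on the chemistry (assumption).** Ring A is numbered C1 (prenyl), C2, C3, C4 (aryloxy), C5 (carboxyl), C6 (hydroxyl). Ring B is numbered C1' (ether oxygen), C2' (hydroxyl), C4' (methyl), C6' (hydroxymethyl). The target has no stereocentre and the prenyl double bond has no geometric isomers, so nothing stereochemical has to be set.

## Structural features

The target is a diaryl ether: two benzene rings joined through one oxygen, with no further ring and no stereocentre. Ring A is 1,2,3,4-tetrasubstituted, with the prenyl group on C1, the ether oxygen on C4, the carboxyl on C5 and a phenolic hydroxyl on C6. Ring B carries the ether oxygen on C1' between a hydroxyl on C2' and a hydroxymethyl group on C6', and a methyl on C4'. Three groups are fragile towards acid: the carboxylic acid between two oxygen-bearing carbons would decarboxylate, the C6 phenol ortho to the prenyl group would close a chroman, and the benzylic alcohol can ionise or lactonise onto the acid. Hydrogenolysis is also excluded because it would saturate the prenyl alkene, so the end of the synthesis has to be basic or nucleophilic. The real difficulty is the ether oxygen, flanked by ortho substituents on both rings (two on ring B), together with the contiguous C4–C5–C6 pattern of ring A. The key step exploits the fact that C4 and C5 are neighbours and that C6 bears oxygen: a C4–C5 aryne polarised by the C6 alkoxy group accepts the ring B oxygen at C4 and a one-carbon electrophile at C5.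

## Logic of the disconnections

**23 to 21.** No skeletal bond is cut. Two O–CH3 bonds (on the C6 and C2' oxygens) and one O–Si bond (benzylic oxygen) are added back. The C6 methyl ether steers the aryne, the C2' methyl ether comes with 13, and the silyl ether keeps the benzylic alkoxide from competing with the phenoxide. The forward step has to unmask three hydroxyls without acid.

**21 to 12, 16 and 17.** The C4–O(aryl) bond and the C5–carboxyl bond are cut. This divides the molecule into two halves of similar size plus a one-carbon unit, and removes the hindered etherification and the carboxylation in one move. The forward step must add the phenoxide at C4 rather than C5, and the C5 anion must meet 17 before it meets a proton.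

**12 to 10 (through 11).** The O–S bond of the triflate is cut and the oxygen is returned to a secondary carbamate, which serves as both protecting group and directing group. The forward step must remove it under conditions that leave the neighbouring C–Si bond intact.

**10 to 6.** The C–Si bond at the carbon between the carbamate oxygen and the methoxy group is cut. That carbon is activated by both oxygens, so silicon is introduced by directed metalation without a halogen. Ring deprotonation must be faster than removal of the benzylic–allylic protons of the prenyl group.

**6 to 5.** The O–C(O)N bond is cut; the phenol adds to an isocyanate. Placing the carbamate after the prenylation means the organolithium chemistry that builds the side chain meets only a phenoxide, and the N–H carbamate is made directly before the metalation that needs it.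

**5 to 1 and 2.** The aryl–CH2 bond of the prenyl group is cut to an aryl bromide and an allylic bromide. The forward step needs bromine–lithium exchange on the lithium salt of 1, and substitution at the CH2 end of 2 on carbon rather than on the phenoxide oxygen.

**16 to 15 to 14 to 13.** The O–Si bond is cut, the benzylic alcohol is returned to the aldehyde, and the C6'–CHO bond is cut. 13 has one free ortho position and a blocked para position, so ortho-formylation is unambiguous. Silylation must take the primary hydroxyl and leave the hindered phenol free.

## Other disconnections considered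

Alternative 1: benzannulation of ring A on an aryloxyalkyne.
- Cut: ring A is taken apart at C5–C6, C3–C4 and C1–C6, leaving the diazo dienone A1 and the aryloxyalkyne A2, in which the ether oxygen is already bound to an sp carbon.
- Forward key step: light would convert A1 by Wolff rearrangement into a vinylketene. (2+2) addition to A2, four-electron opening of the cyclobutenone, six-electron closure of the dienylketene and tautomerisation would give phenol A3.
- In favour: the ring A pattern follows from the polarity of the ketene–alkyne addition. C6 emerges as a free phenol, so ring A needs no ether cleavage, which is better than the chosen plan. The hindered ether bond is never formed on an arene, which equals the aryne approach in avoiding a metal-catalysed etherification.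
- Against:
  - C5 arrives as a silyloxymethyl group, two oxidation levels below the acid. Desilylation and two oxidations would follow beside an electron-rich phenol and a prenyl group.
  - A2 must be made from the hindered ring B phenol, and aryloxyalkynes are weaker ketene partners than alkoxy- or siloxyalkynes.
  - A1 is a skipped dienone whose doubly allylic CH2 invites migration of the double bond.
  - The acetal groups on ring B call for acid at the end, next to the o-prenylphenol.
- Comparison: on structure the two plans are equal, since both fix the C4/C5/C6 pattern by polarity. On mechanism the benzannulation is an established reaction class while the chosen key step is not, so this alternative is better on precedent. On step economy it is clearly longer, by the oxidation-state adjustment and the preparation of A1 and A2.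

Alternative 2: ring B by anionic electrocyclisation of an aryloxy diester.
- Cut: ring B is opened between C2' and C3', leaving diester A4, an aryloxy butenedioate carrying an isobutenyl group.
- Forward key step: base would remove a proton from a terminal methyl to give a trienolate. Its terminal carbon C3' would bond to the ester carbon C2'; loss of methoxide and tautomerisation would give phenol A5.
- In favour: the ether bond would be made by addition–elimination of a simple ring A phenoxide on an activated acyclic alkene, so no hindered arylation is needed. The C2' hydroxyl emerges free, so ring B needs no demethylation, which is better than the chosen plan.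
- Against:
  - A5 lacks the C5 carboxyl. It would have to be introduced later by metalation between the two ring A oxygens, in the presence of an ester and a phenol that both need protection or adjustment.
  - The C6' ester must be reduced to the alcohol at the right moment.
  - Only the isomer of A4 with the C2' ester cis to the isobutenyl group can close, so the geometry of a tetrasubstituted alkene has to be controlled.
  - The ring A methyl ether still has to be cleaved.
- Comparison: on structure it solves ring B but leaves the C4–C5–C6 problem of ring A to separate steps, whereas the chosen plan makes the C–O and C–C bonds together. On mechanism the anionic cyclisation is the equal or the better of the chosen plan in precedent. On step economy it is longer.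

Alternative 3: pyrone to benzoate with a prenyl siloxyalkyne.
- Cut: C1–C2 and C5–C6 of ring A are cut, leaving the 4-aryloxypyrone ester A6 and the siloxyalkyne A7.
- Forward key step: inverse-electron-demand (4+2) addition of A7 across C3 and C6 of the pyrone, then loss of CO2 from the bridged adduct, would give benzoate A8.
- In favour: all four ring A substituents arrive at their final oxidation level. The C6 oxygen comes as a silyl ether removable by fluoride, which is better than the chosen plan. Regiochemistry follows from pairing the nucleophilic alkyne carbon with C6 of the pyrone, and loss of CO2 makes aromatisation irreversible. Convergence is equal to that of the chosen plan.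
- Against:
  - The 4-aryloxy group donates into the pyrone and lowers its electron demand. Heating or an activator such as AgNTf2 would be needed, with a labile siloxyalkyne and acid-sensitive acetals present.
  - A7 has to come from ynolate chemistry.
  - A6 requires displacement at C4 of a pyrone by the hindered ring B phenoxide.
  - The methyl ester of A8 is flanked by two ortho oxygens and resists saponification, and the acetals need acid next to the o-prenylphenol.
- Comparison: on structure it is equal in regiochemical control. On mechanism it rests on a known cycloaddition class and is better in precedent. On step economy it is comparable or slightly longer, and its endgame is less safe than a purely nucleophilic one.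

Key step: step 8

## Route

Step 1
Reactants: 1 4-bromo-3-methoxyphenol; 2 prenyl bromide (1-bromo-3-methylbut-2-ene)
Product: 5 3-methoxy-4-(3-methylbut-2-enyl)phenol, via lithium bromophenoxide 3 (not isolated), via dilithiated phenoxide 4 (not isolated)
Conditions: n-BuLi (1 equiv), THF, −78 °C; t-BuLi (2 equiv), −78 °C; CuBr·SMe2 (cat.), 2 (1 equiv), −78 to −20 °C; aq NH4Cl
Reagents that add atoms: none
Why: The phenol is first turned into its lithium salt, which is inert to organolithiums and needs no protecting group; bromine–lithium exchange with t-BuLi then gives the aryllithium, and copper-catalysed allylic substitution at the unhindered CH2 end of 2 should give the linear prenylarene. The cold lithium phenoxide is far less nucleophilic than the arylcopper species, so O-alkylation is not expected with one equivalent of 2.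

Step 2
Reactants: 5 3-methoxy-4-(3-methylbut-2-enyl)phenol
Product: 6 3-methoxy-4-(3-methylbut-2-enyl)phenyl N-(propan-2-yl)carbamate
Conditions: i-PrNCO, Et3N (cat.), CH2Cl2, rt
Reagents that add atoms: isopropyl isocyanate, CC(C)N=C=O
Why: Base-catalysed addition of a phenol to an isocyanate (carbamoylation); the secondary carbamate is preferred to a dialkylcarbamate because it directs the ortho metalation after N-silylation and can later be removed by a mild amine base without loss of the ortho C–Si bond.

Step 3
Reactants: 6 3-methoxy-4-(3-methylbut-2-enyl)phenyl N-(propan-2-yl)carbamate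
Product: 10 3-methoxy-4-(3-methylbut-2-enyl)-2-(trimethylsilyl)phenyl N-(propan-2-yl)carbamate, via N-silyl carbamate 7 (not isolated), via ortho-lithiated carbamate 8 (not isolated), via doubly silylated carbamate 9 (not isolated)
Conditions: TBSOTf, TMEDA, Et2O, 0 °C to rt; n-BuLi, TMEDA, −78 °C; TMSCl, −78 °C to rt; aq NaHSO4
Reagents that add atoms: chlorotrimethylsilane, C[Si](C)(C)Cl
Why: Directed ortho metalation of an aryl carbamate whose acidic N–H is masked by in situ N-silylation (one equivalent of n-BuLi is consumed by the TMEDA triflate salt); the C–H between the carbamate oxygen and the methoxy group is activated by both, so lithiation at −78 °C should outpace removal of the benzylic–allylic protons, and cold silylation forestalls the anionic Fries shift. The N–Si bond is hydrolysed on work-up.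

Step 4
Reactants: 10 3-methoxy-4-(3-methylbut-2-enyl)-2-(trimethylsilyl)phenyl N-(propan-2-yl)carbamate
Product: 12 3-methoxy-4-(3-methylbut-2-enyl)-2-(trimethylsilyl)phenyl trifluoromethanesulfonate, via silylphenol 11 (not isolated)
Conditions: Et2NH, DBU, MeCN, 40 °C; then PhNTf2, rt
Reagents that add atoms: N-phenylbis(trifluoromethanesulfonimide), O=S(=O)(N(c1ccccc1)S(=O)(=O)C(F)(F)F)C(F)(F)F
Why: E1cB cleavage of the N–H carbamate (DBU removes the proton, the phenoxide leaves, diethylamine traps the isocyanate) followed by triflation of the phenoxide in the same flask; no hydroxide or fluoride is present, so the aryl–silicon bond should survive.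

Step 5
Reactants: 13 creosol (2-methoxy-4-methylphenol)
Product: 14 2-hydroxy-3-methoxy-5-methylbenzaldehyde
Conditions: MgCl2, Et3N, (CH2O)n, MeCN, reflux; aq HCl
Reagents that add atoms: paraformaldehyde (as formaldehyde), C=O
Why: Magnesium-mediated ortho-formylation of a phenol (Casnati–Skattebøl reaction); the magnesium phenoxide delivers formaldehyde to the only free ortho position, and a second formaldehyde oxidises the hydroxymethyl intermediate.

Step 6
Reactants: 14 2-hydroxy-3-methoxy-5-methylbenzaldehyde
Product: 15 2-(hydroxymethyl)-6-methoxy-4-methylphenol
Conditions: NaBH4, MeOH, 0 °C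
Reagents that add atoms: none
Why: Borohydride reduction of an aryl aldehyde; a near-neutral work-up avoids ionisation of the o-hydroxybenzyl alcohol.

Step 7
Reactants: 15 2-(hydroxymethyl)-6-methoxy-4-methylphenol
Product: 16 2-methoxy-4-methyl-6-(triisopropylsilyloxymethyl)phenol
Conditions: TIPSCl, imidazole, DMF, 0 °C to rt
Reagents that add atoms: chlorotriisopropylsilane, CC(C)[Si](Cl)(C(C)C)C(C)C
Why: Chemoselective silylation; the bulky silyl chloride should take the primary hydroxyl in preference to the phenol, which is flanked on both sides and hydrogen-bonded.

Step 8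
Reactants: 12 3-methoxy-4-(3-methylbut-2-enyl)-2-(trimethylsilyl)phenyl trifluoromethanesulfonate; 16 2-methoxy-4-methyl-6-(triisopropylsilyloxymethyl)phenol; 17 carbon dioxide
Product: 21 2-methoxy-6-[2-methoxy-4-methyl-6-(triisopropylsilyloxymethyl)phenoxy]-3-(3-methylbut-2-enyl)benzoic acid, via potassium phenoxide 18 (not isolated), via aryne 19 (not isolated), via arylpotassium 20 (not isolated)
Conditions: 16, KH, THF, 0 °C; then 18-crown-6, KF, CO2 (1 atm), slow addition of 12, THF, 0 °C to rt; aq KHSO4 (pH 3), 0 °C
Reagents that add atoms: none
Why: Proposed new method: fluoride attacks the trimethylsilyl group of 12 and triflate leaves, giving aryne 19 between C4 and C5; the C6 methoxy group withdraws σ-electron density and distorts the aryne so that C4 is the more electrophilic terminus, and phenoxide 18 should add there while the charge develops at C5 in an in-plane orbital flanked by two C–O bonds. Arylpotassium 20 is then carboxylated by dissolved CO2, so the C4–O and C5–carboxyl bonds form in one operation; the closest known reactions are the three-component coupling of arynes, amines and CO2 to anthranilic acids under KF and 18-crown-6 in THF, and the O-arylation of phenols by arynes from ortho-silylaryl triflates. No ring closes and no stereocentre is formed. Two selectivities are needed: the site of phenoxide addition, secured by the C6 methoxy group, and capture of the anion by CO2 rather than by a proton, secured by preforming the phenoxide with KH (no O–H or N–H remains), by using THF instead of acetonitrile, whose C–H bonds would protonate the aryl anion, and by a CO2-saturated solution. Ring B has no free ortho or para position, so CO2 can bind the phenoxide only reversibly at oxygen, and the triisopropylsilyl ether is expected to withstand KF at these temperatures. Slow addition of 12 keeps the aryne concentration low and limits its capture by the product carboxylate.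

Step 9
Reactants: 21 2-methoxy-6-[2-methoxy-4-methyl-6-(triisopropylsilyloxymethyl)phenoxy]-3-(3-methylbut-2-enyl)benzoic acid
Product: 23 2-hydroxy-6-[2-hydroxy-6-(hydroxymethyl)-4-methylphenoxy]-3-(3-methylbut-2-enyl)benzoic acid, via silyl-protected bisphenol 22 (not isolated)
Conditions: NaSEt, DMF, 120 °C (degassed); then TBAF, rt to 40 °C; aq HCl (pH 3), 0 °C
Reagents that add atoms: none
Why: Thiolate SN2 displacement at the two O-methyl carbons (nucleophilic dealkylation of aryl methyl ethers) unmasks both phenols without acid, which the o-prenylphenol and the 2,6-dioxygenated benzoic acid would not tolerate; fluoride then cleaves the primary silyl ether in the same flask.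

## Compound list

1 | 4-bromo-3-methoxyphenol | COc1cc(O)ccc1Br | starting material
2 | prenyl bromide (1-bromo-3-methylbut-2-ene) | CC(C)=CCBr | starting material
3 | lithium 4-bromo-3-methoxyphenoxide | [Li+].[O-]c1ccc(Br)c(OC)c1 | intermediate
4 | lithium 4-lithio-3-methoxyphenoxide | [Li+].[O-]c1ccc([Li])c(OC)c1 | intermediate
5 | 3-methoxy-4-(3-methylbut-2-enyl)phenol | COc1cc(O)ccc1CC=C(C)C | intermediate
6 | 3-methoxy-4-(3-methylbut-2-enyl)phenyl N-(propan-2-yl)carbamate | COc1cc(OC(=O)NC(C)C)ccc1CC=C(C)C | intermediate
7 | 3-methoxy-4-(3-methylbut-2-enyl)phenyl N-(tert-butyldimethylsilyl)-N-(propan-2-yl)carbamate | COc1cc(OC(=O)N(C(C)C)[Si](C)(C)C(C)(C)C)ccc1CC=C(C)C | intermediate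
8 | [6-[N-(tert-butyldimethylsilyl)-N-(propan-2-yl)carbamoyloxy]-2-methoxy-3-(3-methylbut-2-enyl)phenyl]lithium | COc1c([Li])c(OC(=O)N(C(C)C)[Si](C)(C)C(C)(C)C)ccc1CC=C(C)C | intermediate
9 | 3-methoxy-4-(3-methylbut-2-enyl)-2-(trimethylsilyl)phenyl N-(tert-butyldimethylsilyl)-N-(propan-2-yl)carbamate | COc1c([Si](C)(C)C)c(OC(=O)N(C(C)C)[Si](C)(C)C(C)(C)C)ccc1CC=C(C)C | intermediate
10 | 3-methoxy-4-(3-methylbut-2-enyl)-2-(trimethylsilyl)phenyl N-(propan-2-yl)carbamate | COc1c([Si](C)(C)C)c(OC(=O)NC(C)C)ccc1CC=C(C)C | intermediate
11 | 3-methoxy-4-(3-methylbut-2-enyl)-2-(trimethylsilyl)phenol | COc1c([Si](C)(C)C)c(O)ccc1CC=C(C)C | intermediate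
12 | 3-methoxy-4-(3-methylbut-2-enyl)-2-(trimethylsilyl)phenyl trifluoromethanesulfonate | CC(C)=CCc1ccc(OS(=O)(=O)C(F)(F)F)c([Si](C)(C)C)c1OC | intermediate
13 | creosol (2-methoxy-4-methylphenol) | COc1cc(C)ccc1O | starting material
14 | 2-hydroxy-3-methoxy-5-methylbenzaldehyde | COc1cc(C)cc(C=O)c1O | intermediate
15 | 2-(hydroxymethyl)-6-methoxy-4-methylphenol | COc1cc(C)cc(CO)c1O | intermediate
16 | 2-methoxy-4-methyl-6-(triisopropylsilyloxymethyl)phenol | COc1cc(C)cc(CO[Si](C(C)C)(C(C)C)C(C)C)c1O | intermediate
17 | carbon dioxide | O=C=O | starting material
18 | potassium 2-methoxy-4-methyl-6-(triisopropylsilyloxymethyl)phenoxide | COc1cc(C)cc(CO[Si](C(C)C)(C(C)C)C(C)C)c1[O-].[K+] | intermediate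
19 | 3-methoxy-4-(3-methylbut-2-enyl)benzyne (1,2-didehydro-3-methoxy-4-(3-methylbut-2-enyl)benzene) | COC1=C(CC=C(C)C)C=CC#C1 | intermediate
20 | [2-methoxy-6-[2-methoxy-4-methyl-6-(triisopropylsilyloxymethyl)phenoxy]-3-(3-methylbut-2-enyl)phenyl]potassium | CC(C)=CCc1ccc(Oc2c(OC)cc(C)cc2CO[Si](C(C)C)(C(C)C)C(C)C)c([K])c1OC | intermediate
21 | 2-methoxy-6-[2-methoxy-4-methyl-6-(triisopropylsilyloxymethyl)phenoxy]-3-(3-methylbut-2-enyl)benzoic acid | CC(C)=CCc1ccc(Oc2c(OC)cc(C)cc2CO[Si](C(C)C)(C(C)C)C(C)C)c(C(=O)O)c1OC | intermediate
22 | 2-hydroxy-6-[2-hydroxy-4-methyl-6-(triisopropylsilyloxymethyl)phenoxy]-3-(3-methylbut-2-enyl)benzoic acid | CC(C)=CCc1ccc(Oc2c(O)cc(C)cc2CO[Si](C(C)C)(C(C)C)C(C)C)c(C(=O)O)c1O | intermediate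
23 | 2-hydroxy-6-[2-hydroxy-6-(hydroxymethyl)-4-methylphenoxy]-3-(3-methylbut-2-enyl)benzoic acid | CC(C)=CCc1ccc(Oc2c(O)cc(C)cc2CO)c(C(=O)O)c1O | target

## Step count and least certain steps

Total: 9 steps. Longest linear sequence: 6 steps (steps 1, 2, 3, 4, 8 and 9, from 1); the ring B branch is 3 steps (5, 6, 7) before the coupling.

**Step 8 (key step, proposed new method).** The C5 anion may be protonated before it is carboxylated, by traces of water, by phenol left undeprotonated or by the α-C–H of THF; this would give the simple diaryl ether. A second risk is O-carbonation of the phenoxide by CO2, which lowers the concentration of free phenoxide and could let the carbonate oxygen add to the aryne, followed by acyl transfer to C5. Attack of fluoride on the silyl ether and erosion of regioselectivity are lesser risks. Fallback (known chemistry), from 12 and 16, returning at 21: CsF in MeCN without CO2 should give the O-arylation product, triisopropyl{[3-methoxy-2-[3-methoxy-4-(3-methylbut-2-enyl)phenoxy]-5-methylphenyl]methoxy}silane F1. This is also the by-product expected from premature protonation in the main step, so it is not lost. Its C5–H lies between the aryloxy and methoxy oxygens; directed metalation with n-BuLi and TMEDA in THF at −78 to −30 °C should give the C5 aryllithium, [2-methoxy-6-[2-methoxy-4-methyl-6-(triisopropylsilyloxymethyl)phenoxy]-3-(3-methylbut-2-enyl)phenyl]lithium F2, and CO2 with acidic work-up should then give 21.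

**Step 9.** Cleavage of the ring B methyl ether, on an electron-rich ring of a molecule that is already a dianion, may be incomplete at a temperature the carboxylate tolerates; longer heating invites radical addition of thiol to the prenyl alkene and loss of CO2. Fallback, from 14, returning at 22: the ring B oxygen is carried as an allyl ether that zerovalent palladium removes at rt. AlCl3 and pyridine should cleave the methyl ether of 14 to 2,3-dihydroxy-5-methylbenzaldehyde F3. The dianion (NaH, DMSO) is allylated with one equivalent of allyl bromide at the more nucleophilic 3-oxygen to give 3-(allyloxy)-2-hydroxy-5-methylbenzaldehyde F4. NaBH4 gives 2-(allyloxy)-6-(hydroxymethyl)-4-methylphenol F5, and TIPSCl with imidazole gives 2-(allyloxy)-4-methyl-6-(triisopropylsilyloxymethyl)phenol F6. The conditions of step 8 applied to F6, 12 and 17 should give 2-[2-(allyloxy)-4-methyl-6-(triisopropylsilyloxymethyl)phenoxy]-6-methoxy-3-(3-methylbut-2-enyl)benzoic acid F7. Pd(PPh3)4 and morpholine remove the allyl group to give 2-[2-hydroxy-4-methyl-6-(triisopropylsilyloxymethyl)phenoxy]-6-methoxy-3-(3-methylbut-2-enyl)benzoic acid F8. NaSEt then has only the ring A methyl ether to cleave, giving 22, and fluoride completes the route as in step 9.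

**Step 3.** n-BuLi with TMEDA may deprotonate the benzylic–allylic CH2 of the prenyl group in competition with the ring C–H, which would lead to silylation or double-bond migration in the side chain. Fallback, from 1, returning at 11: silicon is introduced before the prenyl group, with an amide base that does not touch the bromide. Diethylcarbamoyl chloride and K2CO3 give 4-bromo-3-methoxyphenyl N,N-diethylcarbamate F9. LiN(iPr)2 with TMSCl present in THF at −78 °C should give 4-bromo-3-methoxy-2-(trimethylsilyl)phenyl N,N-diethylcarbamate F10. n-BuLi, then CuBr·SMe2 and 2, give 3-methoxy-4-(3-methylbut-2-enyl)-2-(trimethylsilyl)phenyl N,N-diethylcarbamate F11. LiAlH4 in THF at reflux cleaves the carbamate reductively to 11, which is triflated with PhNTf2 and DBU as in the second half of step 4.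

**Step 1.** Bromine–lithium exchange on the electron-rich, aggregated lithium aryloxide may be incomplete; the aryllithium may be protonated before it is allylated; and substitution may occur at the tertiary end of the allylic bromide or on the phenoxide oxygen. Fallback, from 1, returning at 5: the phenol is masked as a silyl ether and the prenyl group is introduced by palladium-catalysed cross-coupling instead of organolithium chemistry. TIPSCl and imidazole give (4-bromo-3-methoxyphenoxy)triisopropylsilane F12. Zinc dust and LiCl in THF convert 2 into prenylzinc bromide F13. A linear-selective Negishi coupling of F12 with F13, catalysed by Pd(OAc)2 and a dialkylbiarylphosphine such as CPhos at rt, should give triisopropyl[3-methoxy-4-(3-methylbut-2-enyl)phenoxy]silane F14, and TBAF in THF then releases 5.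

**Step 7.** The phenol may be silylated along with, or instead of, the primary alcohol, and the o-hydroxybenzyl alcohol may ionise and oligomerise if the medium becomes acidic. Fallback, from 15, returning at 16: both hydroxyls are silylated with TIPSOTf and 2,6-lutidine to give triisopropyl{[3-methoxy-5-methyl-2-(triisopropylsilyloxy)phenyl]methoxy}silane F15. KHF2 in MeOH at rt to 50 °C then removes only the aryl silyl ether, which is far more labile than the alkyl silyl ether, leaving 16.

## Further compounds

F1 | step 8 | triisopropyl{[3-methoxy-2-[3-methoxy-4-(3-methylbut-2-enyl)phenoxy]-5-methylphenyl]methoxy}silane | CC(C)=CCc1ccc(Oc2c(OC)cc(C)cc2CO[Si](C(C)C)(C(C)C)C(C)C)cc1OC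
F2 | step 8 | [2-methoxy-6-[2-methoxy-4-methyl-6-(triisopropylsilyloxymethyl)phenoxy]-3-(3-methylbut-2-enyl)phenyl]lithium | CC(C)=CCc1ccc(Oc2c(OC)cc(C)cc2CO[Si](C(C)C)(C(C)C)C(C)C)c([Li])c1OC
F3 | step 9 | 2,3-dihydroxy-5-methylbenzaldehyde | Cc1cc(O)c(O)c(C=O)c1
F4 | step 9 | 3-(allyloxy)-2-hydroxy-5-methylbenzaldehyde | C=CCOc1cc(C)cc(C=O)c1O
F5 | step 9 | 2-(allyloxy)-6-(hydroxymethyl)-4-methylphenol | C=CCOc1cc(C)cc(CO)c1O
F6 | step 9 | 2-(allyloxy)-4-methyl-6-(triisopropylsilyloxymethyl)phenol | C=CCOc1cc(C)cc(CO[Si](C(C)C)(C(C)C)C(C)C)c1O
F7 | step 9 | 2-[2-(allyloxy)-4-methyl-6-(triisopropylsilyloxymethyl)phenoxy]-6-methoxy-3-(3-methylbut-2-enyl)benzoic acid | CC(C)=CCc1ccc(Oc2c(OCC=C)cc(C)cc2CO[Si](C(C)C)(C(C)C)C(C)C)c(C(=O)O)c1OC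
F8 | step 9 | 2-[2-hydroxy-4-methyl-6-(triisopropylsilyloxymethyl)phenoxy]-6-methoxy-3-(3-methylbut-2-enyl)benzoic acid | CC(C)=CCc1ccc(Oc2c(O)cc(C)cc2CO[Si](C(C)C)(C(C)C)C(C)C)c(C(=O)O)c1OC
F9 | step 3 | 4-bromo-3-methoxyphenyl N,N-diethylcarbamate | CCN(CC)C(=O)Oc1ccc(Br)c(OC)c1
F10 | step 3 | 4-bromo-3-methoxy-2-(trimethylsilyl)phenyl N,N-diethylcarbamate | CCN(CC)C(=O)Oc1ccc(Br)c(OC)c1[Si](C)(C)C
F11 | step 3 | 3-methoxy-4-(3-methylbut-2-enyl)-2-(trimethylsilyl)phenyl N,N-diethylcarbamate | CCN(CC)C(=O)Oc1ccc(CC=C(C)C)c(OC)c1[Si](C)(C)C
F12 | step 1 | (4-bromo-3-methoxyphenoxy)triisopropylsilane | COc1cc(O[Si](C(C)C)(C(C)C)C(C)C)ccc1Br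
F13 | step 1 | prenylzinc bromide (bromo(3-methylbut-2-enyl)zinc) | CC(C)=CC[Zn]Br
F14 | step 1 | triisopropyl[3-methoxy-4-(3-methylbut-2-enyl)phenoxy]silane | COc1cc(O[Si](C(C)C)(C(C)C)C(C)C)ccc1CC=C(C)C
F15 | step 7 | triisopropyl{[3-methoxy-5-methyl-2-(triisopropylsilyloxy)phenyl]methoxy}silane | COc1cc(C)cc(CO[Si](C(C)C)(C(C)C)C(C)C)c1O[Si](C(C)C)(C(C)C)C(C)C
A1 | alternative 1 | (E)-1-diazo-7-methylocta-3,6-dien-2-one | CC(C)=CC/C=C/C(=O)C=[N+]=[N-]
A2 | alternative 1 | tert-butyl{3-[2-(methoxymethoxy)-6-(methoxymethoxymethyl)-4-methylphenoxy]prop-2-ynoxy}dimethylsilane | COCOc1cc(C)cc(COCOC)c1OC#CCO[Si](C)(C)C(C)(C)C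
A3 | alternative 1 | 2-(tert-butyldimethylsilyloxymethyl)-3-[2-(methoxymethoxy)-6-(methoxymethoxymethyl)-4-methylphenoxy]-6-(3-methylbut-2-enyl)phenol | CC(C)=CCc1ccc(Oc2c(OCOC)cc(C)cc2COCOC)c(CO[Si](C)(C)C(C)(C)C)c1O
A4 | alternative 2 | dimethyl (Z)-2-[3-methoxy-4-(3-methylbut-2-enyl)phenoxy]-3-(2-methylprop-1-enyl)but-2-enedioate | COC(=O)/C(Oc1ccc(CC=C(C)C)c(OC)c1)=C(\C=C(C)C)C(=O)OC
A5 | alternative 2 | methyl 3-hydroxy-2-[3-methoxy-4-(3-methylbut-2-enyl)phenoxy]-5-methylbenzoate | COC(=O)c1cc(C)cc(O)c1Oc1ccc(CC=C(C)C)c(OC)c1
A6 | alternative 3 | methyl 4-[2-(methoxymethoxy)-6-(methoxymethoxymethyl)-4-methylphenoxy]-2-oxo-2H-pyran-3-carboxylate | COC(=O)C1=C(Oc2c(OCOC)cc(C)cc2COCOC)C=COC1=O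
A7 | alternative 3 | triisopropyl[(5-methylhex-4-en-1-ynyl)oxy]silane | CC(C)=CCC#CO[Si](C(C)C)(C(C)C)C(C)C
A8 | alternative 3 | methyl 6-[2-(methoxymethoxy)-6-(methoxymethoxymethyl)-4-methylphenoxy]-3-(3-methylbut-2-enyl)-2-(triisopropylsilyloxy)benzoate | CC(C)=CCc1ccc(Oc2c(OCOC)cc(C)cc2COCOC)c(C(=O)OC)c1O[Si](C(C)C)(C(C)C)C(C)C
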